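## Analysis of the target

Betaethrin A (19) is a diaryl ether of two benzene rings and has no stereocentre. Ring A is a methyl benzoate with CO2Me at C1, a free hydrogen-bonded phenol at C2, a methyl group at C4 and the ether oxygen at C6. Ring B is tetrasubstituted: the ether oxygen at C1' is flanked by a free phenol at C2' and an acetoxymethyl group at C6', and C4' carries a methoxy group. The sensitive points are the benzylic acetate (solvolysis, acyl transfer to a phenoxide), the electron-rich 1,2,4-trioxygenated ring B (oxidation when deprotonated) and the two phenols, which must stay free beside an ester made on a primary alcohol. Two things make the synthesis hard. The ether oxygen sits between two ortho substituents on ring B and next to the ester on ring A, so an aryl–oxygen coupling would be slow. Ring B also carries three different oxygen functions that must be told apart. The strategy rests on ring B being a resorcinol monomethyl ether: C2'-OH and C4'-OMe are meta, C1' bears a heteroatom and C6' a carbon substituent. This is the pattern produced when a vinylketene (supplying C2', C5', C6', C1') combines with an alkoxyalkyne (supplying C3', C4'). The only geometric element to control is the enol ether double bond of the acyclic precursor.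

## Retrosynthetic reasoning

**19 to 18.** The acetate C–O bond is cut last, because the benzylic acetate is the most fragile group. The forward step must acylate the primary alcohol of triol 18 while leaving both phenols free.

**18 to 17.** The ring A phenol and the benzylic oxygen are traced back to two silyl ethers in 17, so that one fluoride treatment frees both.

**17 to 10 and 12 (key disconnection).** Ring B is taken apart at C2'–C3', C4'–C5' and C1'–C2'. This dismantles the hindered ring and leaves the hindered ether untouched: the ether oxygen becomes the oxygen of an enol ether in diazo enone 10, which can be made without aryl–oxygen coupling. The two ring B oxygens are differentiated by origin. The ketone carbon of 10 becomes C2'-OH and methoxyacetylene 12 delivers C4'-OMe. The forward reaction has to achieve a Wolff shift to a vinylketene, a regioselective [2+2] with 12, a 4π opening and a 6π closure. The ring A phenol of 10 is silylated because a free O–H would intercept the ketene or the carbene.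

**10 to 9 to 8.** The bond between the acyl carbon and the diazo carbon is cut, which leads to acid chloride 9. The chloride is drawn from silyl ester 8 so that it forms under neutral conditions.

**8 to 7 to 6.** These are protecting-group operations. The side-chain carboxyl is carried as the tert-butyl ester of 6 and unmasked by acid to give 7. Hydroxide is avoided because it would add to the β-carbon of this vinylogous carbonate and expel the ring A phenoxide, and it would have to distinguish two esters. The benzylic oxygen therefore wears tert-butyldiphenylsilyl, which survives that acid. Silylation of 7 then caps the phenol and the acid together.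

**6 to 4 and 5.** The vinyl C–O bond is cut. Ring A comes as the symmetric diol 5, so there is no regiochemical question, only mono-substitution. The forward step is an addition–elimination on enol tosylate 4, which should settle in the E geometry.

**4 to 3 to 2 to 1.** The enol sulfonate comes from formyl ester 3. Its formyl C–C bond is cut α to the ester, back to silyl ether 2 and hydroxy ester 1.

**12 to 11.** The alkyne comes from chloroacetal 11 by twofold elimination.

## Alternatives that were turned down

**Alternative 1:** Ring A stays aromatic and the C6–O and C1–carboxyl bonds are cut together. In the forward step, fluoride-induced elimination of silyl triflate A2 would release an aryne. The caesium salt of the ring B phenol A3 would add at the aryne carbon meta to methoxy, and the resulting aryl anion would be carboxylated by carbon dioxide (A4) to give acid A1.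
- For it: one flask forms the hindered ether bond and a C–C bond, the methoxy group fixes the regiochemistry, and the plan is more convergent than the chosen one.
- Against it: A3, the difficult ring with three different oxygens, must still be made by stepwise aromatic chemistry. Its phenoxide is flanked on both sides and binds A4 reversibly. The aryl anion can take a proton instead of A4 and end as a simple diaryl ether.
- After the key step, A1 needs esterification, selective cleavage of the ring A methyl ether beside the intact ring B methyl ether, debenzylation next to a benzylic C–O bond, desilylation and acetylation.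
- Comparison: the chosen route is less convergent and its key step is less tested on its exact substrate. In exchange it uses ring A as bought, with the C2 phenol already free, and makes ring B with its oxygens differentiated from the start.

**Alternative 2:** Ring A is cut at C1–C2 and C5–C6. The silyl ketene acetal diene A7 would add to aryloxypropiolate A6, with the nucleophilic diene terminus attacking the oxygen-bearing alkyne carbon. The adduct would aromatise by loss of its methoxy and silyl groups to give salicylate A5.
- For it: a [4+2] addition of a 1,1-dioxygenated diene to an alkynoate is better precedented than the benzannulation used here. Regiochemistry is polarity-controlled and the ring A phenol emerges free. On reliability of the key step this plan is at least equal.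
- Against it: the ring-forming step is spent on ring A, which can be bought. Ring B must first be built as A3 and then turned into the push–pull alkyne A6. The aryloxy donor lowers dienophile reactivity, and its two ortho substituents shield the carbon that must be attacked. The ring B phenol needs a benzyl group that is later removed by hydrogenolysis beside a benzylic oxygen.
- Comparison: the chosen route offers a shorter sequence and no preformed ring B.

**Alternative 3:** Ring A is cut at C1–C6 and C4–C5. The electron-poor pyrone A9 would react as a diene across C3 and C6 with the electron-rich ethynyl ether A10. The bridged lactone would lose its carboxyl bridge in a retro-[4+2] step to give benzoate A8.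
- For it: the aromatisation is irreversible and cleaner than the tautomerisation that finishes the chosen key step. Regiochemistry is clear and the plan is convergent.
- Against it: A10, a terminal aryl ynol ether with two ortho substituents, is prone to hydration and oligomerisation at the temperatures pyrone cycloadditions need. The 4-methoxy group makes A9 a weaker electron-poor diene. A8 carries a ring A methyl ether, so a selective demethylation is added to debenzylation, desilylation and acetylation. Ring B must again be made first as A3.
- Comparison: the chosen route is shorter and ends with the correct ring A phenol.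

Key step: step 9

Assumption: 1, 5 and 11 are purchasable; 12 boils near room temperature and is therefore prepared and used as a cold solution.

## Route

Step 1
Reactants: 1 tert-butyl 3-hydroxypropanoate
Product: 2 tert-butyl 3-[(tert-butyldiphenylsilyl)oxy]propanoate
Conditions: TBDPSCl, imidazole, DMF, 0 °C to rt
Reagents that add atoms: tert-butyl(chloro)diphenylsilane (TBDPSCl), CC(C)(C)[Si](Cl)(c1ccccc1)c1ccccc1
Why: Standard silylation of a primary alcohol; the diphenylsilyl ether is chosen because it must survive the acid that later removes the tert-butyl ester.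

Step 2
Reactants: 2 tert-butyl 3-[(tert-butyldiphenylsilyl)oxy]propanoate
Product: 3 tert-butyl 2-formyl-3-[(tert-butyldiphenylsilyl)oxy]propanoate (racemic, in equilibrium with its hydroxymethylene enol)
Conditions: LiN(iPr)2, THF, −78 °C; HCO2Et, −78 to −20 °C; AcOH quench
Reagents that add atoms: ethyl formate, CCOC=O
Why: Crossed Claisen condensation (α-formylation) of a tert-butyl ester lithium enolate; the low temperature keeps the enolate from expelling the β-silyloxy group, and the product is held as its stabilised 1,3-dicarbonyl anion. The new sp3 centre is racemic and disappears in step 3.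

Step 3
Reactants: 3 tert-butyl 2-formyl-3-[(tert-butyldiphenylsilyl)oxy]propanoate
Product: 4 tert-butyl (E)-2-{[(tert-butyldiphenylsilyl)oxy]methyl}-3-[(4-methylbenzenesulfonyl)oxy]prop-2-enoate
Conditions: TsCl, N-methylimidazole, Et3N, MeCN, 0 °C
Reagents that add atoms: 4-methylbenzenesulfonyl chloride (TsCl), Cc1ccc(cc1)S(Cl)(=O)=O
Why: O-sulfonylation of the enol of an α-formyl ester through the N-sulfonylimidazolium salt; amine conditions without a chelating metal should favour the E enol tosylate (sulfonate trans to the ester). The geometry is not critical, because step 4 passes through a carbanion that can rotate.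

Step 4
Reactants: 4 tert-butyl (E)-2-{[(tert-butyldiphenylsilyl)oxy]methyl}-3-[(4-methylbenzenesulfonyl)oxy]prop-2-enoate; 5 methyl 2,6-dihydroxy-4-methylbenzoate
Product: 6 tert-butyl (E)-2-{[(tert-butyldiphenylsilyl)oxy]methyl}-3-[3-hydroxy-2-(methoxycarbonyl)-5-methylphenoxy]prop-2-enoate
Conditions: 5 (2 equiv), Cs2CO3 (1.1 equiv), MeCN, rt to 40 °C
Reagents that add atoms: none
Why: Nucleophilic vinylic substitution (addition–elimination) of the phenoxide at the unhindered β-carbon of the enol sulfonate. Diol 5 is symmetric, so only mono-substitution must be held, which excess diol and the chelation of the remaining phenol should secure. Reversible phenoxide addition lets the product settle as the more stable E isomer (aryloxy trans to the ester).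

Step 5
Reactants: 6 tert-butyl (E)-2-{[(tert-butyldiphenylsilyl)oxy]methyl}-3-[3-hydroxy-2-(methoxycarbonyl)-5-methylphenoxy]prop-2-enoate
Product: 7 (E)-2-{[(tert-butyldiphenylsilyl)oxy]methyl}-3-[3-hydroxy-2-(methoxycarbonyl)-5-methylphenoxy]prop-2-enoic acid
Conditions: CF3CO2H–CH2Cl2 (1:4), 0 °C to rt
Reagents that add atoms: none
Why: Acidolysis of the tert-butyl ester by alkyl–oxygen cleavage; no nucleophile is present that could attack the β-carbon and expel the ring A phenoxide. The methyl benzoate, the push–pull enol ether and the diphenylsilyl ether are stable to this acid, and the open ring A positions are too hindered for tert-butylation.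

Step 6
Reactants: 7 (E)-2-{[(tert-butyldiphenylsilyl)oxy]methyl}-3-[3-hydroxy-2-(methoxycarbonyl)-5-methylphenoxy]prop-2-enoic acid
Product: 8 tert-butyldimethylsilyl (E)-3-{3-[(tert-butyldimethylsilyl)oxy]-2-(methoxycarbonyl)-5-methylphenoxy}-2-{[(tert-butyldiphenylsilyl)oxy]methyl}prop-2-enoate
Conditions: TBSCl (2.5 equiv), imidazole, DMF, rt; non-acidic work-up
Reagents that add atoms: tert-butyl(chloro)dimethylsilane (TBSCl), CC(C)(C)[Si](C)(C)Cl
Why: One silylation caps the carboxylic acid and the phenol; the aryl silyl ether removes the only O–H that could quench the ketene or carbene of the key step, and the silyl ester is the substrate for neutral acid chloride formation.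

Step 7
Reactants: 8 tert-butyldimethylsilyl (E)-3-{3-[(tert-butyldimethylsilyl)oxy]-2-(methoxycarbonyl)-5-methylphenoxy}-2-{[(tert-butyldiphenylsilyl)oxy]methyl}prop-2-enoate
Product: 10 methyl 2-[(tert-butyldimethylsilyl)oxy]-6-{[(E)-2-{[(tert-butyldiphenylsilyl)oxy]methyl}-4-diazo-3-oxobut-1-en-1-yl]oxy}-4-methylbenzoate, via acid chloride 9 (not isolated)
Conditions: (COCl)2, DMF (cat.), CH2Cl2, 0 °C to rt; concentrate; CH2N2 (4 equiv), Et2O, 0 °C
Reagents that add atoms: diazomethane, C=[N+]=[N-]; oxalyl chloride, O=C(Cl)C(Cl)=O, supplies only the chlorine of intermediate 9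
Why: The Vilsmeier chloroiminium salt converts a silyl ester into the acid chloride without releasing HCl, and acylation of diazomethane (first stage of the Arndt–Eistert sequence) gives the diazomethyl ketone, with a second equivalent taking up HCl. The trisubstituted, donor-substituted double bond is a poor dipolarophile, so pyrazoline formation should not compete.

Step 8
Reactants: 11 2-chloro-1,1-dimethoxyethane
Product: 12 methoxyethyne (methoxyacetylene)
Conditions: NaNH2 (3.3 equiv), liquid NH3, −33 °C; cold aqueous NaCl quench; distil into ClCH2CH2Cl at −20 °C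
Reagents that add atoms: none
Why: Twofold base-induced elimination (loss of methoxide, then of chloride) gives the sodium acetylide, which is protonated on quench; this is the standard preparation of 1-alkoxyalkynes from chloroacetaldehyde acetals.

Step 9
Reactants: 10 methyl 2-[(tert-butyldimethylsilyl)oxy]-6-{[(E)-2-{[(tert-butyldiphenylsilyl)oxy]methyl}-4-diazo-3-oxobut-1-en-1-yl]oxy}-4-methylbenzoate; 12 methoxyethyne
Product: 17 methyl 2-[(tert-butyldimethylsilyl)oxy]-6-[2-{[(tert-butyldiphenylsilyl)oxy]methyl}-6-hydroxy-4-methoxyphenoxy]-4-methylbenzoate, via vinylketene 13 (not isolated), via alkenylcyclobutenone 14 (not isolated), via dienylketene 15 (not isolated), via cyclohexadienone 16 (not isolated)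
Conditions: 12 (4 equiv), ClCH2CH2Cl (0.05 M, degassed), hν (medium-pressure Hg lamp, Pyrex filter), 5 °C, sealed tube; then 80 °C, sealed tube
Reagents that add atoms: none
Why: Excitation of the s-cis diazo ketone expels nitrogen with a concerted 1,2-shift of the alkenyl carbon (photochemical Wolff rearrangement) and gives vinylketene 13 with the alkene geometry retained. The ketene carbonyl carbon is attacked by the unsubstituted, nucleophilic carbon of 12 and the ketene α-carbon bonds to the methoxy-bearing carbon, a polarity-controlled [2+2] that gives cyclobutenone 14 and forms C2'–C3' and C4'–C5'. On warming, 14 opens by a reversible 4π electrocyclic reaction; only the dienylketene 15 with the ketene and the alkenyl arm on the same side can go on, and the other rotamer returns to 14. Ring B closes by a thermal disrotatory 6π electrocyclisation (C1'–C2' bond) to dienone 16, which enolises to phenol 17; the closure is pericyclic, not polar. The closest known reaction type is the photochemical Wolff variant of the Danheiser benzannulation of α,β-unsaturated diazomethyl ketones with alkoxy- and siloxyalkynes. No stereocentre is set, since the sp3 carbons of 14 and 16 are lost on aromatisation. The step needs [2+2] regiochemistry, which the ynol ether polarisation secures (methoxy ends meta to the new hydroxyl); an outward aryloxy group at the triene terminus, which the E enol ether of 10 secures while also keeping the ether oxygen away from the carbene centre; and freedom from ketene quenchers, which the silylated ring A phenol and excess 12 secure. The ketene acceptor orbital lies in the plane orthogonal to the donor-substituted diene π system, so the aryloxy group should not switch off the [2+2].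

Step 10
Reactants: 17 methyl 2-[(tert-butyldimethylsilyl)oxy]-6-[2-{[(tert-butyldiphenylsilyl)oxy]methyl}-6-hydroxy-4-methoxyphenoxy]-4-methylbenzoate
Product: 18 methyl 2-hydroxy-6-[2-hydroxy-6-(hydroxymethyl)-4-methoxyphenoxy]-4-methylbenzoate
Conditions: Bu4NF–AcOH (1:1, 3 equiv), THF, 0 °C to rt, Ar
Reagents that add atoms: none
Why: Fluoride cleaves the aryl silyl ether and the primary diphenylsilyl ether in one operation; the AcOH buffer keeps the phenols protonated, so the electron-rich ring B is not oxidised and no phenoxide-driven acyl or aryl migration can start.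

Step 11
Reactants: 18 methyl 2-hydroxy-6-[2-hydroxy-6-(hydroxymethyl)-4-methoxyphenoxy]-4-methylbenzoate
Product: 19 methyl 2-[2-(acetoxymethyl)-6-hydroxy-4-methoxyphenoxy]-6-hydroxy-4-methylbenzoate (betaethrin A)
Conditions: AcOH, PPh3, DIAD, THF, 0 °C
Reagents that add atoms: acetic acid, CC(=O)O
Why: Mitsunobu esterification: only the primary benzylic alcohol becomes an oxyphosphonium leaving group, and acetate, far more acidic than the phenols, is the nucleophile, so both phenols should stay free. No base is present that could move the acetyl group.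

## Compound list

1 | tert-butyl 3-hydroxypropanoate | CC(C)(C)OC(=O)CCO | starting material
2 | tert-butyl 3-[(tert-butyldiphenylsilyl)oxy]propanoate | CC(C)(C)OC(=O)CCO[Si](c1ccccc1)(c1ccccc1)C(C)(C)C | intermediate
3 | tert-butyl 2-formyl-3-[(tert-butyldiphenylsilyl)oxy]propanoate (racemic, enolisable) | CC(C)(C)OC(=O)C(C=O)CO[Si](c1ccccc1)(c1ccccc1)C(C)(C)C | intermediate
4 | tert-butyl (E)-2-{[(tert-butyldiphenylsilyl)oxy]methyl}-3-[(4-methylbenzenesulfonyl)oxy]prop-2-enoate | CC(C)(C)OC(=O)/C(CO[Si](c1ccccc1)(c1ccccc1)C(C)(C)C)=C/OS(=O)(=O)c1ccc(C)cc1 | intermediate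
5 | methyl 2,6-dihydroxy-4-methylbenzoate | COC(=O)c1c(O)cc(C)cc1O | starting material
6 | tert-butyl (E)-2-{[(tert-butyldiphenylsilyl)oxy]methyl}-3-[3-hydroxy-2-(methoxycarbonyl)-5-methylphenoxy]prop-2-enoate | COC(=O)c1c(O)cc(C)cc1O/C=C(\CO[Si](c2ccccc2)(c2ccccc2)C(C)(C)C)C(=O)OC(C)(C)C | intermediate
7 | (E)-2-{[(tert-butyldiphenylsilyl)oxy]methyl}-3-[3-hydroxy-2-(methoxycarbonyl)-5-methylphenoxy]prop-2-enoic acid | COC(=O)c1c(O)cc(C)cc1O/C=C(\CO[Si](c2ccccc2)(c2ccccc2)C(C)(C)C)C(=O)O | intermediate
8 | tert-butyldimethylsilyl (E)-3-{3-[(tert-butyldimethylsilyl)oxy]-2-(methoxycarbonyl)-5-methylphenoxy}-2-{[(tert-butyldiphenylsilyl)oxy]methyl}prop-2-enoate | COC(=O)c1c(O[Si](C)(C)C(C)(C)C)cc(C)cc1O/C=C(\CO[Si](c2ccccc2)(c2ccccc2)C(C)(C)C)C(=O)O[Si](C)(C)C(C)(C)C | intermediate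
9 | (E)-3-{3-[(tert-butyldimethylsilyl)oxy]-2-(methoxycarbonyl)-5-methylphenoxy}-2-{[(tert-butyldiphenylsilyl)oxy]methyl}prop-2-enoyl chloride | COC(=O)c1c(O[Si](C)(C)C(C)(C)C)cc(C)cc1O/C=C(\CO[Si](c2ccccc2)(c2ccccc2)C(C)(C)C)C(=O)Cl | intermediate
10 | methyl 2-[(tert-butyldimethylsilyl)oxy]-6-{[(E)-2-{[(tert-butyldiphenylsilyl)oxy]methyl}-4-diazo-3-oxobut-1-en-1-yl]oxy}-4-methylbenzoate | COC(=O)c1c(O[Si](C)(C)C(C)(C)C)cc(C)cc1O/C=C(\CO[Si](c2ccccc2)(c2ccccc2)C(C)(C)C)C(=O)C=[N+]=[N-] | intermediate
11 | 2-chloro-1,1-dimethoxyethane (chloroacetaldehyde dimethyl acetal) | COC(CCl)OC | starting material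
12 | methoxyethyne (methoxyacetylene) | C#COC | intermediate
13 | methyl 2-[(tert-butyldimethylsilyl)oxy]-6-{[(Z)-2-{[(tert-butyldiphenylsilyl)oxy]methyl}-4-oxobuta-1,3-dien-1-yl]oxy}-4-methylbenzoate (vinylketene, aryloxy trans to the ketene arm) | COC(=O)c1c(O[Si](C)(C)C(C)(C)C)cc(C)cc1O/C=C(\CO[Si](c2ccccc2)(c2ccccc2)C(C)(C)C)C=C=O | intermediate
14 | methyl 2-[(tert-butyldimethylsilyl)oxy]-6-{[(Z)-3-[(tert-butyldiphenylsilyl)oxy]-2-(2-methoxy-4-oxocyclobut-2-en-1-yl)prop-1-en-1-yl]oxy}-4-methylbenzoate (racemic) | COC1=CC(=O)C1/C(CO[Si](c2ccccc2)(c2ccccc2)C(C)(C)C)=C/Oc2cc(C)cc(O[Si](C)(C)C(C)(C)C)c2C(=O)OC | intermediate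
15 | methyl 2-[(tert-butyldimethylsilyl)oxy]-6-{[(1Z,3E)-2-{[(tert-butyldiphenylsilyl)oxy]methyl}-4-methoxy-6-oxohexa-1,3,5-trien-1-yl]oxy}-4-methylbenzoate (dienylketene) | O=C=C/C(OC)=C\C(CO[Si](c1ccccc1)(c1ccccc1)C(C)(C)C)=C\Oc1cc(C)cc(O[Si](C)(C)C(C)(C)C)c1C(=O)OC | intermediate
16 | methyl 2-[(tert-butyldimethylsilyl)oxy]-6-[(2-{[(tert-butyldiphenylsilyl)oxy]methyl}-4-methoxy-6-oxocyclohexa-2,4-dien-1-yl)oxy]-4-methylbenzoate (racemic) | O=C1C=C(OC)C=C(CO[Si](c2ccccc2)(c2ccccc2)C(C)(C)C)C1Oc1cc(C)cc(O[Si](C)(C)C(C)(C)C)c1C(=O)OC | intermediate
17 | methyl 2-[(tert-butyldimethylsilyl)oxy]-6-[2-{[(tert-butyldiphenylsilyl)oxy]methyl}-6-hydroxy-4-methoxyphenoxy]-4-methylbenzoate | COC(=O)c1c(O[Si](C)(C)C(C)(C)C)cc(C)cc1Oc1c(O)cc(OC)cc1CO[Si](c2ccccc2)(c2ccccc2)C(C)(C)C | intermediate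
18 | methyl 2-hydroxy-6-[2-hydroxy-6-(hydroxymethyl)-4-methoxyphenoxy]-4-methylbenzoate | COC(=O)c1c(O)cc(C)cc1Oc1c(O)cc(OC)cc1CO | intermediate
19 | methyl 2-[2-(acetoxymethyl)-6-hydroxy-4-methoxyphenoxy]-6-hydroxy-4-methylbenzoate (betaethrin A) | COC(=O)c1c(O)cc(C)cc1Oc1c(O)cc(OC)cc1COC(C)=O | target

## Step count and risks

Total step count: 11. Longest linear sequence: 10 (steps 1 to 7 and 9 to 11); step 8 is a one-step side branch.

**Step 9 (key step).** Two processes may go wrong.
- The excited diazo ketone may follow carbene paths instead of the concerted shift. These are attack on the silyl ether oxygen to give an oxonium ylide, or light-induced isomerisation of the enol ether, which brings the ether oxygen within reach of the carbene centre.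
- Capture of the vinylketene by the volatile alkyne may be slower than its consumption by the accumulating phenol (acylation) or by dimerisation.

Fallback: generate the same vinylketene in the dark. Setting out from 10, Wolff rearrangement in the presence of water (PhCO2Ag, Et3N, THF–H2O) should give (Z)-4-{3-[(tert-butyldimethylsilyl)oxy]-2-(methoxycarbonyl)-5-methylphenoxy}-3-{[(tert-butyldiphenylsilyl)oxy]methyl}but-3-enoic acid F1. 1-Chloro-N,N,2-trimethylprop-1-en-1-amine should convert it into (Z)-4-{3-[(tert-butyldimethylsilyl)oxy]-2-(methoxycarbonyl)-5-methylphenoxy}-3-{[(tert-butyldiphenylsilyl)oxy]methyl}but-3-enoyl chloride F2. Slow addition of Et3N to F2 and 12 in toluene at 80 °C (sealed tube) should dehydrochlorinate F2 to vinylketene 13, and the thermal cascade comes back to the route at 17.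

**Step 2.** The ester enolate may lose silyloxide by β-elimination before it is formylated, because the leaving group sits β to the carbanion.

Fallback: bypass 2 to 4, setting out from 5. DABCO-catalysed conjugate addition of 5 to tert-butyl propiolate should give tert-butyl (E)-3-[3-hydroxy-2-(methoxycarbonyl)-5-methylphenoxy]prop-2-enoate F3. α-Iodination with N-iodosuccinimide followed by Et3N should give tert-butyl (Z)-3-[3-hydroxy-2-(methoxycarbonyl)-5-methylphenoxy]-2-iodoprop-2-enoate F4. Stille coupling with Bu3SnCH2OH and Pd(PPh3)4 should give tert-butyl (E)-2-(hydroxymethyl)-3-[3-hydroxy-2-(methoxycarbonyl)-5-methylphenoxy]prop-2-enoate F5. TBDPSCl and imidazole should silylate only the primary alcohol and return to the route at 6.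

**Step 4.** The phenoxide may attack sulfur instead of the β-carbon (sulfonyl transfer to the phenol), since the formyl ester enolate is a good leaving group; a second substitution on the remaining phenol is also possible.

Fallback: setting out from 3, PPh3 and CCl4 should give tert-butyl (E)-3-chloro-2-{[(tert-butyldiphenylsilyl)oxy]methyl}prop-2-enoate F6, which has no second electrophilic site. The same addition–elimination with 5 and Cs2CO3 comes back at 6.

**Step 7.** Diazomethane may add across the enoyl double bond as a 1,3-dipole, or acylation of the vinylogous chloroformate may be sluggish.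

Fallback: setting out from 9, coupling with Me4Sn catalysed by PhCH2Pd(PPh3)2Cl (THF, 60 °C) should give methyl 2-[(tert-butyldimethylsilyl)oxy]-6-{[(E)-2-{[(tert-butyldiphenylsilyl)oxy]methyl}-3-oxobut-1-en-1-yl]oxy}-4-methylbenzoate F7. LiN(SiMe3)2 at −78 °C followed by CF3CO2CH2CF3 should give methyl 2-[(tert-butyldimethylsilyl)oxy]-6-{[(E)-2-{[(tert-butyldiphenylsilyl)oxy]methyl}-6,6,6-trifluoro-3,5-dioxohex-1-en-1-yl]oxy}-4-methylbenzoate F8. Detrifluoroacetylative diazo transfer (MsN3, Et3N, H2O, MeCN) comes back at 10.

**Step 11.** Chemoselectivity may be incomplete: a phenol may act as the nucleophile or be acylated, because three hydroxyl groups are present.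

Fallback: setting out from 18, Ac2O, pyridine and DMAP should give methyl 2-acetoxy-6-[2-acetoxy-6-(acetoxymethyl)-4-methoxyphenoxy]-4-methylbenzoate F9. NH4OAc in aqueous MeOH should cleave only the two aryl acetates and come back at 19.

## Further compounds

F1 | step 9 | (Z)-4-{3-[(tert-butyldimethylsilyl)oxy]-2-(methoxycarbonyl)-5-methylphenoxy}-3-{[(tert-butyldiphenylsilyl)oxy]methyl}but-3-enoic acid | COC(=O)c1c(O[Si](C)(C)C(C)(C)C)cc(C)cc1O/C=C(\CO[Si](c2ccccc2)(c2ccccc2)C(C)(C)C)CC(=O)O
F2 | step 9 | (Z)-4-{3-[(tert-butyldimethylsilyl)oxy]-2-(methoxycarbonyl)-5-methylphenoxy}-3-{[(tert-butyldiphenylsilyl)oxy]methyl}but-3-enoyl chloride | COC(=O)c1c(O[Si](C)(C)C(C)(C)C)cc(C)cc1O/C=C(\CO[Si](c2ccccc2)(c2ccccc2)C(C)(C)C)CC(=O)Cl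
F3 | step 2 | tert-butyl (E)-3-[3-hydroxy-2-(methoxycarbonyl)-5-methylphenoxy]prop-2-enoate | COC(=O)c1c(O)cc(C)cc1O/C=C/C(=O)OC(C)(C)C
F4 | step 2 | tert-butyl (Z)-3-[3-hydroxy-2-(methoxycarbonyl)-5-methylphenoxy]-2-iodoprop-2-enoate | COC(=O)c1c(O)cc(C)cc1O/C=C(\I)C(=O)OC(C)(C)C
F5 | step 2 | tert-butyl (E)-2-(hydroxymethyl)-3-[3-hydroxy-2-(methoxycarbonyl)-5-methylphenoxy]prop-2-enoate | COC(=O)c1c(O)cc(C)cc1O/C=C(\CO)C(=O)OC(C)(C)C
F6 | step 4 | tert-butyl (E)-3-chloro-2-{[(tert-butyldiphenylsilyl)oxy]methyl}prop-2-enoate | CC(C)(C)OC(=O)/C(CO[Si](c1ccccc1)(c1ccccc1)C(C)(C)C)=C/Cl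
F7 | step 7 | methyl 2-[(tert-butyldimethylsilyl)oxy]-6-{[(E)-2-{[(tert-butyldiphenylsilyl)oxy]methyl}-3-oxobut-1-en-1-yl]oxy}-4-methylbenzoate | COC(=O)c1c(O[Si](C)(C)C(C)(C)C)cc(C)cc1O/C=C(\CO[Si](c2ccccc2)(c2ccccc2)C(C)(C)C)C(C)=O
F8 | step 7 | methyl 2-[(tert-butyldimethylsilyl)oxy]-6-{[(E)-2-{[(tert-butyldiphenylsilyl)oxy]methyl}-6,6,6-trifluoro-3,5-dioxohex-1-en-1-yl]oxy}-4-methylbenzoate | COC(=O)c1c(O[Si](C)(C)C(C)(C)C)cc(C)cc1O/C=C(\CO[Si](c2ccccc2)(c2ccccc2)C(C)(C)C)C(=O)CC(=O)C(F)(F)F
F9 | step 11 | methyl 2-acetoxy-6-[2-acetoxy-6-(acetoxymethyl)-4-methoxyphenoxy]-4-methylbenzoate | COC(=O)c1c(OC(C)=O)cc(C)cc1Oc1c(OC(C)=O)cc(OC)cc1COC(C)=O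
A1 | alternative 1 | 2-{2-(benzyloxy)-6-[(tert-butyldimethylsilyloxy)methyl]-4-methoxyphenoxy}-6-methoxy-4-methylbenzoic acid | COc1cc(C)cc(Oc2c(OCc3ccccc3)cc(OC)cc2CO[Si](C)(C)C(C)(C)C)c1C(=O)O
A2 | alternative 1 | 3-methoxy-5-methyl-2-(trimethylsilyl)phenyl trifluoromethanesulfonate | COc1cc(C)cc(OS(=O)(=O)C(F)(F)F)c1[Si](C)(C)C
A3 | alternative 1 | 2-(benzyloxy)-6-{[(tert-butyldimethylsilyl)oxy]methyl}-4-methoxyphenol | Oc1c(OCc2ccccc2)cc(OC)cc1CO[Si](C)(C)C(C)(C)C
A4 | alternative 1 | carbon dioxide | O=C=O
A5 | alternative 2 | methyl 2-{2-(benzyloxy)-6-[(tert-butyldimethylsilyloxy)methyl]-4-methoxyphenoxy}-6-hydroxy-4-methylbenzoate | COC(=O)c1c(O)cc(C)cc1Oc1c(OCc2ccccc2)cc(OC)cc1CO[Si](C)(C)C(C)(C)C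
A6 | alternative 2 | methyl 3-[2-(benzyloxy)-6-{[(tert-butyldimethylsilyl)oxy]methyl}-4-methoxyphenoxy]prop-2-ynoate | COC(=O)C#COc1c(OCc2ccccc2)cc(OC)cc1CO[Si](C)(C)C(C)(C)C
A7 | alternative 2 | [(1-methoxy-3-methylbuta-1,3-dien-1-yl)oxy]trimethylsilane (mixture of geometric isomers) | COC(O[Si](C)(C)C)=CC(C)=C
A8 | alternative 3 | methyl 2-{2-(benzyloxy)-6-[(tert-butyldimethylsilyloxy)methyl]-4-methoxyphenoxy}-6-methoxy-4-methylbenzoate | COC(=O)c1c(OC)cc(C)cc1Oc1c(OCc2ccccc2)cc(OC)cc1CO[Si](C)(C)C(C)(C)C
A9 | alternative 3 | methyl 4-methoxy-6-methyl-2-oxo-2H-pyran-3-carboxylate | COC(=O)C1=C(OC)C=C(C)OC1=O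
A10 | alternative 3 | 1-(benzyloxy)-3-{[(tert-butyldimethylsilyl)oxy]methyl}-2-(ethynyloxy)-5-methoxybenzene | C#COc1c(OCc2ccccc2)cc(OC)cc1CO[Si](C)(C)C(C)(C)C
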